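**Plan**

- Retrosynthetic cuts, in order: (a) the C1 carboxyl and the side-chain ketone of the target are rejoined as the O2–C3 enol-lactone bond of 8-hydroxy-6-methoxy-3-undecylisocoumarin, with the 8-OH carried as a methyl ether; (b) the aryl C6–CH2 bond (C4a–C4 of the isocoumarin) is cut to 2,4-dimethoxybenzoic acid and a dodecanoyl sulfoxonium ylide; (c) the ylide C–C(=O) bond is cut to dodecanoyl chloride and trimethylsulfoxonium iodide.
- Enabling feature: C6, which carries the CH2–C(=O)–C11H23 arm, is the only carbon ortho to the C1 carboxyl that is not oxygenated (C2 bears the OH), and arm plus carboxyl together are a ring-opened 3-undecylisocoumarin (pyranone ring B fused to benzene ring A).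
- Forward order: the C13 keto ylide is made first; one rhodium-catalysed step joins the chain to ring A at C6 and closes ring B; the 8-methyl ether is cleaved; hydroxide then reopens ring B to release the open-chain keto acid.
- Stereochemistry: the target has no stereocentre and no configured double bond, so nothing needs to be controlled.

Key step: step 2

Assumption: the target is taken as the open keto acid drawn, not as its cyclic lactol tautomer.

**Route**

Step 1
Reactants: 1 trimethylsulfoxonium iodide; 2 dodecanoyl chloride
Product: 4 1-[dimethyl(oxo)-λ6-sulfanylidene]tridecan-2-one (dodecanoyl sulfoxonium ylide), via dimethylsulfoxonium methylide 3 (not isolated)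
Conditions: 1 (3 equiv), KOtBu (3 equiv), THF, reflux, 2 h; then 2 (1 equiv), 0 °C to rt
Reagents that add atoms: none
Why: Acylation of a sulfur ylide (the Corey–Chaykovsky methylide), in which the methylide carbon of 3 attacks the acyl chloride and a second equivalent of 3 deprotonates the resulting β-keto sulfoxonium salt, should give the carbonyl-stabilised ylide 4 as a bench-stable solid.

Step 2
Reactants: 5 2,4-dimethoxybenzoic acid; 4 1-[dimethyl(oxo)-λ6-sulfanylidene]tridecan-2-one
Product: 7 6,8-dimethoxy-3-undecyl-1H-isochromen-1-one, via ortho-acylmethyl keto acid 6 (not isolated)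
Conditions: [RhCl2(C5Me5)]2 (4 mol%), AgSbF6 (16 mol%), NaOAc (0.5 equiv), 4 (1.5 equiv), (CF3)2CHOH, 80 °C, sealed tube, N2
Reagents that add atoms: none
Why: The cationic C5Me5 complex of trivalent rhodium binds the carboxylate of 5 and undergoes acetate-assisted concerted metalation–deprotonation at C6 to a five-membered rhodacycle; the ylide carbon of 4 then coordinates, dimethyl sulfoxide departs to leave a rhodium carbene, and migratory insertion into the Rh–aryl bond followed by protonolysis forms the aryl C6–CH2 bond of keto acid 6. The closest known reaction type is the carboxylate-directed C–H acylmethylation and annulation of benzoic acids with sulfoxonium ylides under trivalent rhodium or divalent ruthenium catalysis, which delivers 3-substituted isocoumarins. Ring B closes by 6-exo-trig addition of the carboxyl oxygen to the ketone carbonyl and loss of water from the lactol, creating the O2–C3 bond and the C3=C4 enol double bond. No stereocentre is formed. The step needs site selectivity in the C–H activation, and the substrate secures it because C2 carries a methoxy group, so C6–H is the only C–H ortho to the directing carboxylate, while the hydrogens at C3 and C5 cannot be reached through a five-membered metallacycle. Product 7 no longer has a free carboxyl group, so a second carbene insertion is not expected.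

Step 3
Reactants: 7 6,8-dimethoxy-3-undecyl-1H-isochromen-1-one
Product: 9 8-hydroxy-6-methoxy-3-undecyl-1H-isochromen-1-one, via aryloxydichloroborane chelate 8 (not isolated)
Conditions: BCl3 (1 M in CH2Cl2, 1.5 equiv), CH2Cl2, −78 °C to 0 °C; then H2O, aq. NaHCO3
Reagents that add atoms: none
Why: Chelation-controlled Lewis-acid cleavage of an aryl methyl ether, in which BCl3 bridges the lactone carbonyl oxygen and the peri 8-methoxy oxygen in a six-membered chelate so that chloride removes only that methyl group, should leave the unchelated 6-methoxy group and the enol lactone untouched at low temperature, and aqueous work-up hydrolyses 8 to the phenol.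

Step 4
Reactants: 9 8-hydroxy-6-methoxy-3-undecyl-1H-isochromen-1-one
Product: 11 2-hydroxy-4-methoxy-6-(2-oxotridecyl)benzoic acid, via dipotassium phenoxide carboxylate 10 (not isolated)
Conditions: KOH (2 M aq., 4 equiv), THF, 50 °C, N2; then 1 M HCl to pH 3, 0 °C, immediate extraction
Reagents that add atoms: potassium hydroxide, [K+].[OH-] (supplies the new carboxyl oxygen)
Why: Saponification of an enol lactone, in which hydroxide adds to C1 and the ring opens to a carboxylate and an enolate that is protonated irreversibly to the ketone, should give the salt 10, and cold acidification to pH 3 frees the salicylic acid without the heat or dehydrating acid that decarboxylation or relactonisation would require.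

**Compound list**

1 | trimethylsulfoxonium iodide | C[S+](C)(C)=O.[I-] | starting material
2 | dodecanoyl chloride | CCCCCCCCCCCC(=O)Cl | starting material
3 | dimethylsulfoxonium methylide | C=S(C)(C)=O | intermediate (not isolated)
4 | 1-[dimethyl(oxo)-λ6-sulfanylidene]tridecan-2-one | CCCCCCCCCCCC(=O)C=S(C)(C)=O | intermediate
5 | 2,4-dimethoxybenzoic acid | COc1ccc(C(=O)O)c(OC)c1 | starting material
6 | 2,4-dimethoxy-6-(2-oxotridecyl)benzoic acid | CCCCCCCCCCCC(=O)Cc1cc(OC)cc(OC)c1C(=O)O | intermediate (not isolated)
7 | 6,8-dimethoxy-3-undecyl-1H-isochromen-1-one | CCCCCCCCCCCC1=Cc2cc(OC)cc(OC)c2C(=O)O1 | intermediate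
8 | 8-(dichloroboranyloxy)-6-methoxy-3-undecyl-1H-isochromen-1-one | CCCCCCCCCCCC1=Cc2cc(OC)cc(OB(Cl)Cl)c2C(=O)O1 | intermediate (not isolated)
9 | 8-hydroxy-6-methoxy-3-undecyl-1H-isochromen-1-one | CCCCCCCCCCCC1=Cc2cc(OC)cc(O)c2C(=O)O1 | intermediate
10 | dipotassium 4-methoxy-2-oxido-6-(2-oxotridecyl)benzoate | CCCCCCCCCCCC(=O)Cc1cc(OC)cc([O-])c1C(=O)[O-].[K+].[K+] | intermediate (not isolated)
11 | 2-hydroxy-4-methoxy-6-(2-oxotridecyl)benzoic acid | CCCCCCCCCCCC(=O)Cc1cc(OC)cc(O)c1C(=O)O | target

**Step count**

Total steps: 4. Longest linear sequence: 4 steps (1/2 → 4 → 7 → 9 → 11); acid 5 enters at step 2.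

**Steps most likely to fail**

Step 2. The carboxylate-directed metalation of the electron-rich acid may be slow. Protodecarboxylation of 5 and decomposition or self-coupling of the alkyl keto ylide could then compete with carbene transfer, and the cyclodehydration of 6 may stop short. The fallback drops C–H activation and builds the same CH2–C(=O) unit by lateral lithiation. It sets out from 2, which with MeNHOMe·HCl and K2CO3 in CH2Cl2/H2O at 0 °C should give N-methoxy-N-methyldodecanamide F1. Purchased methyl 2,4-dimethoxy-6-methylbenzoate F2 is deprotonated at the benzylic methyl group with LiN(iPr)2 (2.2 equiv) in THF at −78 °C to methyl 2-(lithiomethyl)-4,6-dimethoxybenzoate F3. This anion is acylated by F1 and, after aqueous NH4Cl quench, should give methyl 2,4-dimethoxy-6-(2-oxotridecyl)benzoate F4. Heating F4 with catalytic TsOH·H2O in toluene should close the enol lactone with loss of methanol, so the fallback comes back to the route at 7.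

Step 4. Hydroxide attack on the lactone carbonyl may be sluggish once the neighbouring phenol is deprotonated. During acidification the electron-rich salicylic acid may lose CO2, or ring B may close again by cyclodehydration. The fallback avoids aqueous acid by freeing the carboxyl group under neutral conditions. It sets out from 9, which with NaOCH2Ph (2.2 equiv) in PhCH2OH/THF at rt should open by transesterification to benzyl 2-hydroxy-4-methoxy-6-(2-oxotridecyl)benzoate F5. Hydrogenolysis of F5 (H2, 1 atm, Pd/C, EtOAc, rt) then removes the benzyl group without touching the alkyl ketone, so the fallback comes back to the route at 11.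

Step 3. Discrimination between the two aryl methyl ethers may be incomplete, or the Lewis acid together with liberated HCl may attack the enol lactone. The fallback replaces selective cleavage by exhaustive cleavage and selective re-methylation. It sets out from 7, which with excess BBr3 in CH2Cl2 (−78 °C to rt) should give 6,8-dihydroxy-3-undecyl-1H-isochromen-1-one F6. Treatment of F6 with MeI (1.05 equiv) and K2CO3 in acetone at rt should methylate only the 6-OH, because the 8-OH is held in a hydrogen bond to the lactone carbonyl and is far less nucleophilic. The fallback comes back to the route at 9.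

**Further compounds**

F1 | step 2 | N-methoxy-N-methyldodecanamide | CCCCCCCCCCCC(=O)N(C)OC
F2 | step 2 | methyl 2,4-dimethoxy-6-methylbenzoate | COC(=O)c1c(C)cc(OC)cc1OC
F3 | step 2 | methyl 2-(lithiomethyl)-4,6-dimethoxybenzoate | [Li]Cc1cc(OC)cc(OC)c1C(=O)OC
F4 | step 2 | methyl 2,4-dimethoxy-6-(2-oxotridecyl)benzoate | CCCCCCCCCCCC(=O)Cc1cc(OC)cc(OC)c1C(=O)OC
F5 | step 4 | benzyl 2-hydroxy-4-methoxy-6-(2-oxotridecyl)benzoate | CCCCCCCCCCCC(=O)Cc1cc(OC)cc(O)c1C(=O)OCc1ccccc1
F6 | step 3 | 6,8-dihydroxy-3-undecyl-1H-isochromen-1-one | CCCCCCCCCCCC1=Cc2cc(O)cc(O)c2C(=O)O1
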